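## Retrosynthetic overview

- Target 19 (ring numbering: C1 carbonyl, C2=C3, C4–OMe, C5H2, fully substituted C6) ⇒ 18: the C6–allyl bond is made last by palladium-catalysed decarboxylative allylation. The allyl ester is the temporary activating group of C6 and leaves as CO2.
- 18 ⇒ 16 ⇒ 8 + 13: the only ring formed, the six-membered carbocycle, is closed at C5–C6 in a one-flask double alkylation of the CH2 group of acyclic β-keto ester 8. The lactate-derived α-keto triflate 13 reacts first (inversion), then C5 intramolecularly; the C2=C3 double bond follows by dehydrogenation.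
- Enabling feature: C6 is α to the ring carbonyl C1 and bears an allyl group. As the central carbon of an allyl β-keto ester it is a soft carbon acid that can be alkylated twice, and the ester then returns as the allyl substituent.
- Chiral pool: C1–C5 with the C4 centre are the five carbons of L-glutamic acid (γ-CO2H → C1, Cα → C4 with retention, α-CO2H → C5H2). The CH(CH3)–C(=O) unit of the side chain is L-lactic acid; the arene is bought as (3,4-dimethoxyphenyl)magnesium bromide.

Key step: step 10

Remark: compounds 14 to 18 are carried as mixtures of epimers at the carbon that becomes C6, because step 12 passes through a planar enolate at this carbon and sets it anew.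

## Route

Step 1
Reactants: 1 L-glutamic acid
Product: 2 (2S)-5-oxooxolane-2-carboxylic acid
Conditions: NaNO2, aq. HCl, 0 °C to rt
Reagents that add atoms: none
Why: Diazotisation of the α-amino acid, in which the α-carboxylate displaces N2 to an α-lactone that the γ-carboxylate opens, so two inversions should give net retention and the S centre that becomes C4 of the ring.

Step 2
Reactants: 2 (2S)-5-oxooxolane-2-carboxylic acid
Product: 3 (5S)-5-(hydroxymethyl)oxolan-2-one
Conditions: BH3·SMe2, THF, 0 °C to rt; then MeOH
Reagents that add atoms: none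
Why: Chemoselective borane reduction of a carboxylic acid beside a lactone (acyloxyborane pathway), which does not involve the stereocentre.

Step 3
Reactants: 3 (5S)-5-(hydroxymethyl)oxolan-2-one
Product: 4 (5S)-5-(chloromethyl)oxolan-2-one
Conditions: PPh3, N-chlorosuccinimide, CH2Cl2, 0 °C to rt
Reagents that add atoms: N-chlorosuccinimide, ClN1C(=O)CCC1=O
Why: Appel-type chlorination (SN2 of chloride on the alkoxyphosphonium ion) at the primary carbon, giving a leaving group that stays inert until step 10.

Step 4
Reactants: 4 (5S)-5-(chloromethyl)oxolan-2-one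
Product: 5 (4S)-5-chloro-4-hydroxy-N-methoxy-N-methylpentanamide
Conditions: MeNHOMe·HCl, AlMe3, CH2Cl2, 0 °C to rt; aq. potassium sodium tartrate work-up; used directly
Reagents that add atoms: N,O-dimethylhydroxylamine hydrochloride, CNOC.Cl
Why: Aluminium amide aminolysis of the lactone to the Weinreb amide (acyl substitution at the lactone carbonyl), which leaves the C–O stereocentre untouched.

Step 5
Reactants: 5 (4S)-5-chloro-4-hydroxy-N-methoxy-N-methylpentanamide
Product: 6 (4S)-5-chloro-N,4-dimethoxy-N-methylpentanamide
Conditions: Me3OBF4, 1,8-bis(dimethylamino)naphthalene, CH2Cl2, rt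
Reagents that add atoms: trimethyloxonium tetrafluoroborate, C[O+](C)C.F[B-](F)(F)F
Why: O-Methylation with an oxonium salt and a non-nucleophilic base, under which a γ-hydroxy Weinreb amide should neither relactonise nor close to the epoxide as an alkoxide would, and the C–O bond at the stereocentre is not broken.

Step 6
Reactants: 6 (4S)-5-chloro-N,4-dimethoxy-N-methylpentanamide; 7 prop-2-en-1-yl acetate (allyl acetate)
Product: 8 prop-2-en-1-yl (6S)-7-chloro-6-methoxy-3-oxoheptanoate
Conditions: LiN(i-Pr)2 (3 equiv), 7 (3 equiv), THF, −78 °C; then 6, −78 to −40 °C; aq. NH4Cl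
Reagents that add atoms: none
Why: Crossed Claisen condensation of a lithium ester enolate with a Weinreb amide, in which the chelated tetrahedral intermediate prevents over-addition and the primary chloride does not react with the enolate at this temperature.

Step 7
Reactants: 9 ethyl (2S)-2-hydroxypropanoate (ethyl L-lactate)
Product: 10 (2S)-2-hydroxy-N-methoxy-N-methylpropanamide
Conditions: MeNHOMe·HCl, i-PrMgCl, THF, −20 to 0 °C
Reagents that add atoms: N,O-dimethylhydroxylamine hydrochloride, CNOC.Cl
Why: Magnesium amide aminolysis of the ester to the Weinreb amide, with the α-centre held as a magnesium alkoxide chelate so that the S configuration of L-lactic acid should be kept.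

Step 8
Reactants: 10 (2S)-2-hydroxy-N-methoxy-N-methylpropanamide; 11 (3,4-dimethoxyphenyl)magnesium bromide
Product: 12 (2S)-1-(3,4-dimethoxyphenyl)-2-hydroxypropan-1-one
Conditions: 11 (2.5 equiv), THF, 0 °C to rt; aq. NH4Cl
Reagents that add atoms: none
Why: Ketone synthesis by addition of an arylmagnesium halide to a Weinreb amide, in which one equivalent deprotonates the hydroxyl and the stable chelate stops at the ketone stage without enolisation of the α-centre.

Step 9
Reactants: 12 (2S)-1-(3,4-dimethoxyphenyl)-2-hydroxypropan-1-one
Product: 13 (2S)-1-(3,4-dimethoxyphenyl)-1-oxopropan-2-yl trifluoromethanesulfonate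
Conditions: Tf2O, 2,6-lutidine, CH2Cl2, −78 °C; filtered cold through silica and used at once
Reagents that add atoms: trifluoromethanesulfonic anhydride, FC(F)(F)S(=O)(=O)OS(=O)(=O)C(F)(F)F
Why: O-Sulfonylation of the secondary alcohol with retention (the C–O bond is not touched), giving an α-keto triflate whose non-nucleophilic leaving group cannot racemise it by exchange.

Step 10
Reactants: 8 prop-2-en-1-yl (6S)-7-chloro-6-methoxy-3-oxoheptanoate; 13 (2S)-1-(3,4-dimethoxyphenyl)-1-oxopropan-2-yl trifluoromethanesulfonate
Product: 16 prop-2-en-1-yl (5S)-1-[(2S)-1-(3,4-dimethoxyphenyl)-1-oxopropan-2-yl]-5-methoxy-2-oxocyclohexane-1-carboxylate (both C1 epimers), via open-chain chloride 14 (not isolated), via open-chain iodide 15 (not isolated)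
Conditions: NaH (1.0 equiv), THF, 0 °C; 13, −78 to 0 °C; then KOt-Bu (1.05 equiv), NaI (0.2 equiv), t-BuOH–THF, 60 °C
Reagents that add atoms: none
Why: Mechanism: the sodium enolate of 8, a soft carbon acid between the future ring carbonyl and the allyl ester, displaces triflate from 13 by SN2 with inversion to give 14, and the potassium enolate of 14, after in situ halide exchange to iodide 15, attacks the CH2–I carbon intramolecularly, which forms the ring bond between the fully substituted carbon (C6 of the target) and the ring CH2 (C5). The closest known reaction types are the C-alkylation of β-keto ester anions by α-sulfonyloxy carbonyl compounds with inversion and the cyclisation of 7-halo-3-oxoheptanoates to 2-oxocyclohexane-1-carboxylates. The six-membered ring closes in the 6-(enolendo)-exo-tet mode through a chair-like transition state with the methoxy group equatorial. The side-chain stereocentre is controlled by L-lactic acid (inversion at its carbinol carbon gives S) and the methoxy-bearing centre by L-glutamic acid, while the new fully substituted carbon forms as a mixture of epimers that is of no consequence, because both epimers give the same palladium enolate in step 12. The step needs intermolecular before intramolecular alkylation, secured by a primary chloride that is inert at −78 to 0 °C beside the far more reactive α-keto triflate, and C- rather than O-alkylation in the ring closure, secured by the soft iodide, the hydrogen-bonding t-BuOH medium and the six-membered enolendo geometry. Running both alkylations in one flask avoids isolating 14, whose enolisable 1,4-diketone could dehydrate to a furan, a path that is closed once the ring carbon is fully substituted.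

Step 11
Reactants: 16 prop-2-en-1-yl (5S)-1-[(2S)-1-(3,4-dimethoxyphenyl)-1-oxopropan-2-yl]-5-methoxy-2-oxocyclohexane-1-carboxylate
Product: 18 prop-2-en-1-yl (5R)-1-[(2S)-1-(3,4-dimethoxyphenyl)-1-oxopropan-2-yl]-5-methoxy-2-oxocyclohex-3-ene-1-carboxylate (both C1 epimers), via α-phenylselenide 17 (not isolated)
Conditions: LiN(i-Pr)2 (1.1 equiv), THF, −78 °C; PhSeBr; then H2O2, pyridine, CH2Cl2, 0 °C to rt
Reagents that add atoms: none
Why: Kinetic enolate selenenylation followed by selenoxide syn-elimination, in which the ring ketone can enolise only toward its CH2 group (far more accessible to the amide base than the hindered side-chain methine) and the elimination can only give the conjugated C2=C3 double bond, which changes the descriptor of the methoxy-bearing carbon from S to R without touching the centre.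

Step 12
Reactants: 18 prop-2-en-1-yl (5R)-1-[(2S)-1-(3,4-dimethoxyphenyl)-1-oxopropan-2-yl]-5-methoxy-2-oxocyclohex-3-ene-1-carboxylate
Product: 19 (4R,6R)-6-[(2S)-1-(3,4-dimethoxyphenyl)-1-oxopropan-2-yl]-4-methoxy-6-(prop-2-en-1-yl)cyclohex-2-en-1-one (target)
Conditions: Pd2(dba)3 (2.5 mol %; dba = dibenzylideneacetone), (S)-t-Bu-PHOX [(S)-4-tert-butyl-2-(2-(diphenylphosphino)phenyl)-4,5-dihydrooxazole] (6 mol %), toluene, 30 °C
Reagents that add atoms: none
Why: Decarboxylative allylic alkylation (Tsuji allylation), in which zerovalent palladium ionises the allyl ester, CO2 is lost from either epimer of 18 to give one cross-conjugated palladium dienolate without enolate equilibration, and the allyl group returns to C6 on the face selected by the (S)-phosphinooxazoline ligand (the sense that gives (S)-2-allyl-2-methylcyclohexanone in the parent series, here the R descriptor), which is also the face trans to the C4 methoxy group.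

## Compound list

1 | L-glutamic acid | N[C@@H](CCC(=O)O)C(=O)O | starting material
2 | (2S)-5-oxooxolane-2-carboxylic acid | OC(=O)[C@@H]1CCC(=O)O1 | intermediate
3 | (5S)-5-(hydroxymethyl)oxolan-2-one | OC[C@@H]1CCC(=O)O1 | intermediate
4 | (5S)-5-(chloromethyl)oxolan-2-one | ClC[C@@H]1CCC(=O)O1 | intermediate
5 | (4S)-5-chloro-4-hydroxy-N-methoxy-N-methylpentanamide | ClC[C@@H](O)CCC(=O)N(C)OC | intermediate
6 | (4S)-5-chloro-N,4-dimethoxy-N-methylpentanamide | ClC[C@@H](OC)CCC(=O)N(C)OC | intermediate
7 | prop-2-en-1-yl acetate (allyl acetate) | CC(=O)OCC=C | starting material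
8 | prop-2-en-1-yl (6S)-7-chloro-6-methoxy-3-oxoheptanoate | ClC[C@@H](OC)CCC(=O)CC(=O)OCC=C | intermediate
9 | ethyl (2S)-2-hydroxypropanoate (ethyl L-lactate) | C[C@H](O)C(=O)OCC | starting material
10 | (2S)-2-hydroxy-N-methoxy-N-methylpropanamide | C[C@H](O)C(=O)N(C)OC | intermediate
11 | (3,4-dimethoxyphenyl)magnesium bromide | Br[Mg]c1ccc(OC)c(OC)c1 | starting material
12 | (2S)-1-(3,4-dimethoxyphenyl)-2-hydroxypropan-1-one | C[C@H](O)C(=O)c1ccc(OC)c(OC)c1 | intermediate
13 | (2S)-1-(3,4-dimethoxyphenyl)-1-oxopropan-2-yl trifluoromethanesulfonate | C[C@H](OS(=O)(=O)C(F)(F)F)C(=O)c1ccc(OC)c(OC)c1 | intermediate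
14 | prop-2-en-1-yl (6S)-7-chloro-2-[(2S)-1-(3,4-dimethoxyphenyl)-1-oxopropan-2-yl]-6-methoxy-3-oxoheptanoate (C2 epimers; not isolated) | C[C@@H](C(C(=O)OCC=C)C(=O)CC[C@H](OC)CCl)C(=O)c1ccc(OC)c(OC)c1 | intermediate
15 | prop-2-en-1-yl (6S)-2-[(2S)-1-(3,4-dimethoxyphenyl)-1-oxopropan-2-yl]-7-iodo-6-methoxy-3-oxoheptanoate (C2 epimers; not isolated) | C[C@@H](C(C(=O)OCC=C)C(=O)CC[C@H](OC)CI)C(=O)c1ccc(OC)c(OC)c1 | intermediate
16 | prop-2-en-1-yl (5S)-1-[(2S)-1-(3,4-dimethoxyphenyl)-1-oxopropan-2-yl]-5-methoxy-2-oxocyclohexane-1-carboxylate (C1 epimers) | C=CCOC(=O)C1(C(=O)CC[C@H](OC)C1)[C@H](C)C(=O)c2ccc(OC)c(OC)c2 | intermediate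
17 | prop-2-en-1-yl (5R)-1-[(2S)-1-(3,4-dimethoxyphenyl)-1-oxopropan-2-yl]-5-methoxy-2-oxo-3-(phenylselanyl)cyclohexane-1-carboxylate (same spatial arrangement at C5 as in 16; C1 and C3 epimers; not isolated) | C=CCOC(=O)C1(C(=O)C([Se]c3ccccc3)C[C@H](OC)C1)[C@H](C)C(=O)c2ccc(OC)c(OC)c2 | intermediate
18 | prop-2-en-1-yl (5R)-1-[(2S)-1-(3,4-dimethoxyphenyl)-1-oxopropan-2-yl]-5-methoxy-2-oxocyclohex-3-ene-1-carboxylate (C1 epimers) | C=CCOC(=O)C1(C(=O)C=C[C@H](OC)C1)[C@H](C)C(=O)c2ccc(OC)c(OC)c2 | intermediate
19 | (4R,6R)-6-[(2S)-1-(3,4-dimethoxyphenyl)-1-oxopropan-2-yl]-4-methoxy-6-(prop-2-en-1-yl)cyclohex-2-en-1-one | C=CC[C@]1([C@H](C)C(=O)c2ccc(OC)c(OC)c2)C[C@@H](OC)C=CC1=O | target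

## Step count and risks

Total step count: 12. Longest linear sequence: 9 steps (steps 1 to 6, then 10, 11 and 12, from L-glutamic acid); the side-chain branch is steps 7 to 9.

Steps most likely to fail, in order of risk:

**Step 10.** The fully substituted enolate of 14 may close through oxygen (cyclic enol ether) or too slowly, or the α-keto triflate may lose configurational purity by enolisation before it is displaced. The fallback inverts the order of the two alkylations; it sets out from 8 and comes back at 16. Compound 8 alone is cyclised with KOt-Bu and catalytic NaI in t-BuOH–THF at 60 °C. This passes through prop-2-en-1-yl (6S)-7-iodo-6-methoxy-3-oxoheptanoate F1 (not isolated) and should give prop-2-en-1-yl (5S)-5-methoxy-2-oxocyclohexane-1-carboxylate F2, the ring closure now taking place at an unhindered methine carbanion. The sodium enolate of F2 (NaH, THF) is then C-alkylated with 13 at −78 to 0 °C with inversion, the established way to make 1-substituted 2-oxocyclohexane-1-carboxylates, to give 16.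

**Step 12.** Facial selectivity in the allylation of the cross-conjugated dienolate may be poor if the substrate bias opposes the ligand, or O-allylation may compete. The fallback moves the allylation in front of the dehydrogenation; it sets out from 16 and comes back at 19. Compound 16 is treated with Pd2(dba)3 and (S)-t-Bu-PHOX in toluene. The intermediate is then a plain cyclohexanone enolate, the substrate class for which this catalyst is best established, and should give (2R,4S)-2-[(2S)-1-(3,4-dimethoxyphenyl)-1-oxopropan-2-yl]-4-methoxy-2-(prop-2-en-1-yl)cyclohexan-1-one F3. Kinetic enolisation of F3 (LiN(i-Pr)2, THF, −78 °C) and PhSeBr give the selenide (2R,4R)-2-[(2S)-1-(3,4-dimethoxyphenyl)-1-oxopropan-2-yl]-4-methoxy-6-(phenylselanyl)-2-(prop-2-en-1-yl)cyclohexan-1-one F4 (not isolated). Oxidation with H2O2 and syn-elimination then give 19.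

**Step 11.** The amide base may also deprotonate the side-chain methine next to the aryl ketone, which would epimerise that centre or place selenium on the wrong carbon. The fallback is a base-free dehydrogenation; it sets out from 16 and comes back at 18. Compound 16 is heated with 2-iodoxybenzoic acid in DMSO–fluorobenzene at 70 °C. This dehydrogenation runs through the ring enol and single-electron oxidation and needs no strong base; no new compound is involved.

Further compounds
F1 | step 10 | prop-2-en-1-yl (6S)-7-iodo-6-methoxy-3-oxoheptanoate | IC[C@@H](OC)CCC(=O)CC(=O)OCC=C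
F2 | step 10 | prop-2-en-1-yl (5S)-5-methoxy-2-oxocyclohexane-1-carboxylate (C1 epimers) | C=CCOC(=O)C1C(=O)CC[C@H](OC)C1
F3 | step 12 | (2R,4S)-2-[(2S)-1-(3,4-dimethoxyphenyl)-1-oxopropan-2-yl]-4-methoxy-2-(prop-2-en-1-yl)cyclohexan-1-one | C=CC[C@]1([C@H](C)C(=O)c2ccc(OC)c(OC)c2)C[C@@H](OC)CCC1=O
F4 | step 12 | (2R,4R)-2-[(2S)-1-(3,4-dimethoxyphenyl)-1-oxopropan-2-yl]-4-methoxy-6-(phenylselanyl)-2-(prop-2-en-1-yl)cyclohexan-1-one (C6 epimers) | C=CC[C@]1([C@H](C)C(=O)c2ccc(OC)c(OC)c2)C[C@@H](OC)CC([Se]c3ccccc3)C1=O
F0 | step 11 | none | none
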